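**Retrosynthetic overview**

1. The target is an (S)-4-phenyl-1,5-diazocan-2-one with methyl on N5 and a 4-benzamidobutyl chain (C1'–C4') on N1; the N5-methyl is put on last by reductive methylation of the N5–H lactam.
2. Key disconnection: the central C2'–C3' bond of the butylene chain, made by SN2 attack of a 2-benzamidoethyl cuprate on a CH2 of an N-alkyl aziridine. The secondary amine released by this C–C bond formation enlarges a β-lactam to the eight-membered lactam in the same operation, through a 1,5-diazabicyclo[4.2.0]octane carbinolamine that fragments.
3. Enabling feature: N1 with chain carbons C1'/C2' is a latent aziridine, and N5–C4–C3–C2(=O) is a latent azetidin-2-one whose nitrogen is tied to N1 by the C6–C7–C8 bridge. The diazocanone is therefore a β-lactam enlarged by four atoms as soon as N1 becomes N–H.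
4. Ring order: azetidinone first (from (S)-β-phenylalanine methyl ester, the source of C4), aziridine attached intact, diazocanone last by 4→8 ring enlargement; both small rings are consumed.

Key step: step 4

Assumption: aziridine (ethyleneimine) is taken as a purchasable reagent; it is toxic and volatile and would be handled as a cold solution in a closed system.

**Route**

Step 1
Reactants: 1 methyl (3S)-3-amino-3-phenylpropanoate hydrochloride
Product: 2 (4S)-4-phenylazetidin-2-one
Conditions: t-BuMgCl (3.2 equiv), THF, 0 °C → rt; aq NH4Cl
Reagents that add atoms: none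
Why: Breckpot β-lactam synthesis: the chloromagnesium amide of the β-amino ester acylates itself in a 4-exo-trig closure while the bulky Grignard base does not add to the ester; the C4 stereocentre comes unchanged from 1.

Step 2
Reactants: 2 (4S)-4-phenylazetidin-2-one; 3 1,3-dibromopropane
Product: 4 (4S)-1-(3-bromopropyl)-4-phenylazetidin-2-one
Conditions: 3 (4 equiv), powdered KOH, Bu4NBr (cat.), THF, rt
Reagents that add atoms: none
Why: Phase-transfer N-alkylation of the azetidinone N–H (SN2 at a primary bromide), a standard way to N-alkylate monocyclic β-lactams; the excess of 3 should suppress double alkylation and the stereocentre is not involved.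

Step 3
Reactants: 4 (4S)-1-(3-bromopropyl)-4-phenylazetidin-2-one; 5 aziridine
Product: 6 (4S)-1-[3-(aziridin-1-yl)propyl]-4-phenylazetidin-2-one
Conditions: 5 (6 equiv), K2CO3, MeCN, 40 °C, closed vessel; purification on basic alumina
Reagents that add atoms: none
Why: SN2 N-alkylation of aziridine by the primary bromide; the large excess of volatile aziridine should suppress quaternization of the product, and the resulting tertiary aziridine nitrogen cannot transamidate the β-lactam.

Step 4
Reactants: 6 (4S)-1-[3-(aziridin-1-yl)propyl]-4-phenylazetidin-2-one; 7 N-(2-chloroethyl)benzamide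
Product: 12 N-{4-[(4S)-2-oxo-4-phenyl-1,5-diazocan-1-yl]butyl}benzamide, via dilithio amide 8 (not isolated), via cuprate 9 (not isolated), via amino β-lactam 10 (not isolated), via bicyclic carbinolamine 11 (not isolated)
Conditions: 7 (3 equiv), n-BuLi (3 equiv), THF, −78 °C; Li powder (2 equiv per Cl), DTBB (5 mol %), −78 °C; CuI (1.5 equiv), −78 → −50 °C; 6 (1 equiv), then BF3·OEt2 (3 equiv), −78 °C; aq NH3/NH4Cl; PhMe, 90 °C
Reagents that add atoms: none
Why: Proposed new method: the soft dialkylcuprate 9 should attack a CH2 of the BF3-bound aziridine of 6 in an SN2 ring opening (closest known reaction type: BF3-promoted alkylation of N-alkylaziridines by lithium dialkylcuprates; the new element is the cuprate made from the N,C-dilithiated chloroethyl amide 8), which forms the C2'–C3' bond and at the same time turns the inert tertiary aziridine nitrogen into the secondary amine of 10. Once the ammonia work-up has freed this amine, it should attack the strained β-lactam carbonyl through a six-membered transition state (6-exo-trig) to give the 1,5-diazabicyclo[4.2.0]octane carbinolamine 11, whose shared C–N bond then breaks to release the eight-membered lactam 12 (closest known reaction type: transamidative ring enlargement of 1-(3-aminopropyl)azetidin-2-ones, driven by β-lactam strain). No stereocentre is created: C4 comes unchanged from 1, and the carbinolamine carbon of 11 is destroyed again in the fragmentation. The step needs chemoselectivity for the aziridine carbon over the β-lactam carbonyl, which the low temperature, the soft copper nucleophile and the preferential binding of BF3 to the basic aziridine nitrogen should secure. It also needs the nitrogen to stay silent until the C–C bond exists, which the tertiary aziridine guarantees because it cannot be acylated.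

Step 5
Reactants: 12 N-{4-[(4S)-2-oxo-4-phenyl-1,5-diazocan-1-yl]butyl}benzamide
Product: 13 N-{4-[(4S)-5-methyl-2-oxo-4-phenyl-1,5-diazocan-1-yl]butyl}benzamide
Conditions: 37 % aq HCHO, NaBH(OAc)3, ClCH2CH2Cl, rt; aq NaHCO3
Reagents that add atoms: formaldehyde, C=O
Why: Reductive amination of the secondary N5–H amine with formaldehyde (iminium formation, then hydride delivery from the triacetoxyborohydride); the lactam and benzamide nitrogens are not nucleophilic enough to react and C4 is not epimerized under these mild conditions.

**Compound list**

1 | methyl (3S)-3-amino-3-phenylpropanoate hydrochloride | Cl.COC(=O)C[C@@H](c1ccccc1)N | starting material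
2 | (4S)-4-phenylazetidin-2-one | O=C1C[C@@H](c2ccccc2)N1 | intermediate
3 | 1,3-dibromopropane | BrCCCBr | starting material
4 | (4S)-1-(3-bromopropyl)-4-phenylazetidin-2-one | O=C1C[C@@H](c2ccccc2)N1CCCBr | intermediate
5 | aziridine | C1CN1 | starting material
6 | (4S)-1-[3-(aziridin-1-yl)propyl]-4-phenylazetidin-2-one | O=C1C[C@@H](c2ccccc2)N1CCCN1CC1 | intermediate
7 | N-(2-chloroethyl)benzamide | ClCCNC(=O)c1ccccc1 | starting material
8 | N-lithio-N-(2-lithioethyl)benzamide | [Li]CCN([Li])C(=O)c1ccccc1 | intermediate (not isolated)
9 | lithium bis[2-(N-lithiobenzamido)ethyl]cuprate | [Li+].[Li]N(CC[Cu-]CCN([Li])C(=O)c1ccccc1)C(=O)c1ccccc1 | intermediate (not isolated)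
10 | N-[4-({3-[(4S)-2-oxo-4-phenylazetidin-1-yl]propyl}amino)butyl]benzamide | O=C1C[C@@H](c2ccccc2)N1CCCNCCCCNC(=O)c1ccccc1 | intermediate (not isolated)
11 | N-{4-[(8S)-6-hydroxy-8-phenyl-1,5-diazabicyclo[4.2.0]octan-5-yl]butyl}benzamide (configuration at C6 not controlled and not relevant) | OC12C[C@@H](c3ccccc3)N1CCCN2CCCCNC(=O)c1ccccc1 | intermediate (not isolated)
12 | N-{4-[(4S)-2-oxo-4-phenyl-1,5-diazocan-1-yl]butyl}benzamide | N1CCCN(CCCCNC(=O)c2ccccc2)C(=O)C[C@H]1c1ccccc1 | intermediate
13 | N-{4-[(4S)-5-methyl-2-oxo-4-phenyl-1,5-diazocan-1-yl]butyl}benzamide | CN1CCCN(CCCCNC(=O)c2ccccc2)C(=O)C[C@H]1c1ccccc1 | target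

**Step count**

Total steps: 5. Longest linear sequence: 5 steps (1 → 2 → 4 → 6 → 12 → 13); fragment 7 is used as purchased.

**Steps most likely to fail**

Step 4 (proposed new method). Transfer of the 2-amidoethyl group to the activated aziridine carbon may be outrun by β-elimination of the organometallic with loss of ethene, by cationic oligomerization of the BF3-activated aziridine, or by alkylation at the amidate nitrogen or oxygen instead of carbon. The fallback uses known chemistry, forms the same chain bond as an alkene, sets out from 4 and returns at 12. Bromide 4 is heated with excess allylamine and K2CO3 in MeCN, which should give (4S)-4-phenyl-1-[3-(prop-2-en-1-ylamino)propyl]azetidin-2-one F1. Without isolation this should enlarge by transamidation to (4S)-4-phenyl-1-(prop-2-en-1-yl)-1,5-diazocan-2-one F2. Olefin cross-metathesis of the p-toluenesulfonic acid salt of F2 with excess commercial N-allylbenzamide (Hoveyda–Grubbs II catalyst, CH2Cl2, 40 °C) should give N-{(2E)-4-[(4S)-2-oxo-4-phenyl-1,5-diazocan-1-yl]but-2-en-1-yl}benzamide F3. Hydrogenation of the alkene (H2, PtO2, EtOAc, rt, chosen to spare the benzylic C–N bond) then gives 12.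

Step 3. Over-alkylation of the product aziridine to an aziridinium ion, followed by bromide ring opening and oligomerization, may consume 6 as it forms. The fallback avoids alkylating aziridine with a halide, sets out from 1 and 5 and returns at 6. Aza-Michael addition of 5 to acrolein (Et2O, 0 °C) should give 3-(aziridin-1-yl)propanal F4. Condensation with the free base of 1 (MgSO4, CH2Cl2) should give methyl (3S)-3-{[3-(aziridin-1-yl)propylidene]amino}-3-phenylpropanoate F5. Reduction without isolation (NaBH4, MeOH, 0 °C) should give methyl (3S)-3-{[3-(aziridin-1-yl)propyl]amino}-3-phenylpropanoate F6. Breckpot ring closure of this N-alkyl β-amino ester (t-BuMgCl, THF, 0 °C) then gives 6 directly, so steps 2 and 3 are both bypassed.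

Step 1. Intermolecular acylation (oligoamide formation) may compete with the four-membered ring closure of the magnesium amide. The fallback changes from amide-anion acylation of an ester to carboxyl activation, sets out from 1 and returns at 2. Saponification (LiOH, THF/H2O, then adjustment to pH 7) should give (3S)-3-amino-3-phenylpropanoic acid F7. Cyclodehydration with PPh3 and 2,2'-dipyridyl disulfide in MeCN at reflux under dilution then gives 2.

**Further compounds**

F1 | step 4 | (4S)-4-phenyl-1-[3-(prop-2-en-1-ylamino)propyl]azetidin-2-one | O=C1C[C@@H](c2ccccc2)N1CCCNCC=C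
F2 | step 4 | (4S)-4-phenyl-1-(prop-2-en-1-yl)-1,5-diazocan-2-one | O=C1C[C@@H](c2ccccc2)NCCCN1CC=C
F3 | step 4 | N-{(2E)-4-[(4S)-2-oxo-4-phenyl-1,5-diazocan-1-yl]but-2-en-1-yl}benzamide | O=C1C[C@@H](c2ccccc2)NCCCN1C/C=C/CNC(=O)c1ccccc1
F4 | step 3 | 3-(aziridin-1-yl)propanal | O=CCCN1CC1
F5 | step 3 | methyl (3S)-3-{[3-(aziridin-1-yl)propylidene]amino}-3-phenylpropanoate | COC(=O)C[C@@H](c1ccccc1)N=CCCN1CC1
F6 | step 3 | methyl (3S)-3-{[3-(aziridin-1-yl)propyl]amino}-3-phenylpropanoate | COC(=O)C[C@@H](c1ccccc1)NCCCN1CC1
F7 | step 1 | (3S)-3-amino-3-phenylpropanoic acid | OC(=O)C[C@@H](c1ccccc1)N
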